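**Strategy.** Everything rests on disconnecting the C3=C4 double bond of the 2H-chromene (pyran ring). Ring-closing olefin metathesis joins an aryl vinyl group (future C4) to the vinyl group on the tertiary ether carbon (future C3) and closes the pyran ring in one operation. The step exploits that C3=C4 is a cis-disubstituted styrenyl alkene in a six-membered ring and that neither O1–C2 nor any bond to the quaternary C2 is touched, so C2 is bought as (S)-linalool and carried unchanged. The precursor is an open-chain 2-ethenylaryl ether of a linalool-type tertiary alcohol that already carries the complete trimethylcyclohexenyl side chain, built by SNAr etherification, allylic oxidation and sulfone alkylation.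

Key step: step 10

Remark on the chemistry: (S)-(+)-linalool (coriandrol) is taken to be purchasable in high enantiomeric purity. Its purity sets that of the target, because no bond to C2 is broken anywhere in the route. All aryl ethers of the tertiary allylic alcohol are kept below about 50 °C to exclude aromatic Claisen rearrangement.

**Route**

Step 1
Reactants: 1 2-fluoro-5-hydroxybenzaldehyde
Product: 2 2-fluoro-5-(methoxymethoxy)benzaldehyde
Conditions: NaH, THF–DMF, 0 °C; MOMCl, 0 °C → rt
Reagents that add atoms: chloromethyl methyl ether, COCCl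
Why: Williamson-type O-alkylation (MOM protection) of the phenoxide, the only acidic site, should give an acetal that withstands every basic, oxidative and reductive step that follows.

Step 2
Reactants: 3 (S)-(+)-linalool, (3S)-3,7-dimethylocta-1,6-dien-3-ol; 2 2-fluoro-5-(methoxymethoxy)benzaldehyde
Product: 5 (S)-2-[(3,7-dimethylocta-1,6-dien-3-yl)oxy]-5-(methoxymethoxy)benzaldehyde, via potassium (S)-linaloolate 4 (not isolated)
Conditions: KH, 18-crown-6, THF, 0 °C; then 2, 0 °C → rt (up to 45 °C if slow)
Reagents that add atoms: none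
Why: Nucleophilic aromatic substitution (addition–elimination, SNAr): the potassium tertiary alkoxide should attack the fluorine-bearing carbon ortho to the formyl group, which stabilises the Meisenheimer intermediate, and because the C–O bond of linalool is never broken the (S) centre is carried over with retention.

Step 3
Reactants: 5 (S)-2-[(3,7-dimethylocta-1,6-dien-3-yl)oxy]-5-(methoxymethoxy)benzaldehyde
Product: 6 (S)-1-[(3,7-dimethylocta-1,6-dien-3-yl)oxy]-2-ethenyl-4-(methoxymethoxy)benzene
Conditions: Ph3PCH3Br, KOt-Bu, THF, 0 °C → rt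
Reagents that add atoms: methyltriphenylphosphonium bromide, C[P+](c1ccccc1)(c1ccccc1)c1ccccc1.[Br-]
Why: Wittig methylenation of the non-enolisable aryl aldehyde with the unstabilised ylide should give the aryl vinyl group whose inner carbon becomes C4.

Step 4
Reactants: 6 (S)-1-[(3,7-dimethylocta-1,6-dien-3-yl)oxy]-2-ethenyl-4-(methoxymethoxy)benzene
Product: 7 (2E,6S)-6-[2-ethenyl-4-(methoxymethoxy)phenoxy]-2,6-dimethylocta-2,7-dien-1-ol
Conditions: SeO2 (cat.), t-BuOOH, salicylic acid (cat.), CH2Cl2, 0 °C → rt
Reagents that add atoms: tert-butyl hydroperoxide, CC(C)(C)OO (terminal oxidant); selenium dioxide, O=[Se]=O (catalytic oxygen carrier)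
Why: Selenium dioxide allylic oxidation (ene reaction, then [2,3]-sigmatropic shift) should hydroxylate the (E)-methyl group of the gem-dimethyl terminus, the only olefin with allylic C–H bonds at its more substituted end, and so fix the E geometry of the future chain olefin.

Step 5
Reactants: 7 (2E,6S)-6-[2-ethenyl-4-(methoxymethoxy)phenoxy]-2,6-dimethylocta-2,7-dien-1-ol
Product: 8 1-{[(3S,6E)-8-bromo-3,7-dimethylocta-1,6-dien-3-yl]oxy}-2-ethenyl-4-(methoxymethoxy)benzene
Conditions: CBr4, PPh3, CH2Cl2, −20 → 0 °C
Reagents that add atoms: carbon tetrabromide, BrC(Br)(Br)Br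
Why: Appel bromination should convert the primary allylic alcohol into the bromide by SN2 displacement under neutral conditions, which spares the acid-labile tertiary allylic aryl ether and the acetal and leaves the E olefin in place.

Step 6
Reactants: 9 β-cyclocitral, 2,6,6-trimethylcyclohex-1-ene-1-carbaldehyde
Product: 10 β-cyclogeraniol, (2,6,6-trimethylcyclohex-1-en-1-yl)methanol
Conditions: NaBH4, MeOH, 0 °C
Reagents that add atoms: none
Why: Borohydride 1,2-reduction of the hindered enal should give the allylic alcohol.

Step 7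
Reactants: 10 β-cyclogeraniol
Product: 12 {[(2,6,6-trimethylcyclohex-1-en-1-yl)methyl]sulfonyl}benzene (β-cyclogeranyl phenyl sulfone), via β-cyclogeranyl bromide 11 (not isolated)
Conditions: PBr3, pyridine (cat.), Et2O, −10 °C; crude bromide, then PhSO2Na, DMF, rt
Reagents that add atoms: sodium benzenesulfinate, [Na+].[O-]S(=O)c1ccccc1
Why: Bromination of the allylic alcohol with PBr3 followed by SN2 S-alkylation of the sulfinate, whose soft sulfur terminus attacks the primary carbon, should give the allylic sulfone.

Step 8
Reactants: 12 β-cyclogeranyl phenyl sulfone; 8 1-{[(3S,6E)-8-bromo-3,7-dimethylocta-1,6-dien-3-yl]oxy}-2-ethenyl-4-(methoxymethoxy)benzene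
Product: 14 1-{[(3S,6E)-3,7-dimethyl-9-(phenylsulfonyl)-9-(2,6,6-trimethylcyclohex-1-en-1-yl)nona-1,6-dien-3-yl]oxy}-2-ethenyl-4-(methoxymethoxy)benzene (both C9 epimers), via lithiated sulfone 13 (not isolated)
Conditions: n-BuLi, THF, −78 °C; then 8, −78 → −20 °C
Reagents that add atoms: none
Why: Alkylation of an α-sulfonyl carbanion: the lithiated allylic sulfone should react at its α-carbon with the primary allylic bromide by SN2, joining the two fragments with the E olefin retained, while the new sulfone-bearing centre forms unselectively and is erased in step 9.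

Step 9
Reactants: 14 sulfone (both C9 epimers)
Product: 15 1-{[(3S,6E)-3,7-dimethyl-9-(2,6,6-trimethylcyclohex-1-en-1-yl)nona-1,6-dien-3-yl]oxy}-2-ethenyl-4-(methoxymethoxy)benzene
Conditions: Na(Hg) (6% Na), Na2HPO4, MeOH–THF, −20 °C
Reagents that add atoms: none
Why: Reductive desulfonylation by single-electron transfer from the amalgam should cleave the allylic C–S bond, and protonation of the resulting allyl anion at the less hindered exocyclic carbon under phosphate buffering should keep the tetrasubstituted ring olefin.

Step 10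
Reactants: 15 1-{[(3S,6E)-3,7-dimethyl-9-(2,6,6-trimethylcyclohex-1-en-1-yl)nona-1,6-dien-3-yl]oxy}-2-ethenyl-4-(methoxymethoxy)benzene
Product: 16 (2S)-6-(methoxymethoxy)-2-methyl-2-[(3E)-4-methyl-6-(2,6,6-trimethylcyclohex-1-en-1-yl)hex-3-en-1-yl]-2H-chromene
Conditions: second-generation Grubbs catalyst RuCl2(=CHPh)(PCy3)(H2IMes) (5 mol%), CH2Cl2 (0.005 M), 40 °C, argon sparge
Reagents that add atoms: none
Why: The ruthenium benzylidene should first exchange onto the unhindered aryl vinyl group ([2+2] cycloaddition and cycloreversion) to give a 2-alkoxybenzylidene, which then engages the neighbouring vinyl group on C2 intramolecularly; collapse of the ruthenacyclobutane forms C3=C4 and releases ethylene, whose loss drives the closure. The closest known reaction type is ring-closing olefin metathesis of 2-ethenylaryl allyl ethers to 2H-chromenes, including ethers of tertiary allylic alcohols. The pyran ring is closed as a six-membered ring by ring-closing metathesis of the 1,7-diene, and the ring size forces the new alkene to be cis. No stereocentre is created: C2 keeps the (S) configuration of linalool because neither the O1–C2 bond nor any other bond to C2 is broken, in contrast to electrocyclic chromene syntheses that pass through an achiral quinone methide. The step needs chemoselectivity among four C=C bonds: the tetrasubstituted ring olefin is inert, and attack on the trisubstituted chain olefin, which would close a cyclopentene from a carbene on the C2 vinyl group, should be outpaced because initiation at the aryl vinyl group is far faster than at the vinyl group beside the quaternary carbon and six-ring closure onto a terminal olefin is faster than reaction with a trisubstituted one. High dilution should suppress intermolecular metathesis of the aryl vinyl group.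

Step 11
Reactants: 16 (2S)-6-(methoxymethoxy)-2-methyl-2-[(3E)-4-methyl-6-(2,6,6-trimethylcyclohex-1-en-1-yl)hex-3-en-1-yl]-2H-chromene
Product: 17 (2S)-2-methyl-2-[(3E)-4-methyl-6-(2,6,6-trimethylcyclohex-1-en-1-yl)hex-3-en-1-yl]-2H-chromen-6-ol (target)
Conditions: HCl (aq., cat.), MeOH–THF, rt, under argon
Reagents that add atoms: none
Why: Acid-catalysed acetal cleavage (MOM removal by transacetalisation to methanol) should free the phenol under conditions mild enough for the chromene, the isolated olefins and the C2 centre, which is not involved.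

**Compound list**

1 | 2-fluoro-5-hydroxybenzaldehyde | O=Cc1cc(O)ccc1F | starting material
2 | 2-fluoro-5-(methoxymethoxy)benzaldehyde | O=Cc1cc(OCOC)ccc1F | intermediate
3 | (S)-(+)-linalool, (3S)-3,7-dimethylocta-1,6-dien-3-ol | C=C[C@@](C)(O)CCC=C(C)C | starting material
4 | potassium (3S)-3,7-dimethylocta-1,6-dien-3-olate (not isolated) | C=C[C@@](C)([O-])CCC=C(C)C.[K+] | intermediate
5 | (S)-2-[(3,7-dimethylocta-1,6-dien-3-yl)oxy]-5-(methoxymethoxy)benzaldehyde | C=C[C@@](C)(Oc1ccc(OCOC)cc1C=O)CCC=C(C)C | intermediate
6 | (S)-1-[(3,7-dimethylocta-1,6-dien-3-yl)oxy]-2-ethenyl-4-(methoxymethoxy)benzene | C=C[C@@](C)(Oc1ccc(OCOC)cc1C=C)CCC=C(C)C | intermediate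
7 | (2E,6S)-6-[2-ethenyl-4-(methoxymethoxy)phenoxy]-2,6-dimethylocta-2,7-dien-1-ol | C=C[C@@](C)(Oc1ccc(OCOC)cc1C=C)CC/C=C(\C)CO | intermediate
8 | 1-{[(3S,6E)-8-bromo-3,7-dimethylocta-1,6-dien-3-yl]oxy}-2-ethenyl-4-(methoxymethoxy)benzene | C=C[C@@](C)(Oc1ccc(OCOC)cc1C=C)CC/C=C(\C)CBr | intermediate
9 | β-cyclocitral, 2,6,6-trimethylcyclohex-1-ene-1-carbaldehyde | O=CC1=C(C)CCCC1(C)C | starting material
10 | β-cyclogeraniol, (2,6,6-trimethylcyclohex-1-en-1-yl)methanol | OCC1=C(C)CCCC1(C)C | intermediate
11 | β-cyclogeranyl bromide, 2-(bromomethyl)-1,3,3-trimethylcyclohexene (not isolated) | BrCC1=C(C)CCCC1(C)C | intermediate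
12 | β-cyclogeranyl phenyl sulfone, {[(2,6,6-trimethylcyclohex-1-en-1-yl)methyl]sulfonyl}benzene | O=S(=O)(CC1=C(C)CCCC1(C)C)c1ccccc1 | intermediate
13 | lithiated sulfone, [lithio(2,6,6-trimethylcyclohex-1-en-1-yl)methyl]sulfonylbenzene (not isolated) | [Li]C(C1=C(C)CCCC1(C)C)S(=O)(=O)c1ccccc1 | intermediate
14 | 1-{[(3S,6E)-3,7-dimethyl-9-(phenylsulfonyl)-9-(2,6,6-trimethylcyclohex-1-en-1-yl)nona-1,6-dien-3-yl]oxy}-2-ethenyl-4-(methoxymethoxy)benzene, both C9 epimers | C=C[C@@](C)(Oc1ccc(OCOC)cc1C=C)CC/C=C(\C)CC(C1=C(C)CCCC1(C)C)S(=O)(=O)c1ccccc1 | intermediate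
15 | 1-{[(3S,6E)-3,7-dimethyl-9-(2,6,6-trimethylcyclohex-1-en-1-yl)nona-1,6-dien-3-yl]oxy}-2-ethenyl-4-(methoxymethoxy)benzene | C=C[C@@](C)(Oc1ccc(OCOC)cc1C=C)CC/C=C(\C)CCC1=C(C)CCCC1(C)C | intermediate
16 | (2S)-6-(methoxymethoxy)-2-methyl-2-[(3E)-4-methyl-6-(2,6,6-trimethylcyclohex-1-en-1-yl)hex-3-en-1-yl]-2H-chromene | CC1=C(CC/C(C)=C/CC[C@@]2(C)C=Cc3cc(OCOC)ccc3O2)C(C)(C)CCC1 | intermediate
17 | (2S)-2-methyl-2-[(3E)-4-methyl-6-(2,6,6-trimethylcyclohex-1-en-1-yl)hex-3-en-1-yl]-2H-chromen-6-ol | CC1=C(CC/C(C)=C/CC[C@@]2(C)C=Cc3cc(O)ccc3O2)C(C)(C)CCC1 | target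

**Step count.** Total: 11 steps. Longest linear sequence: 9 steps (steps 1–5 and 8–11, from 1 to 17); steps 6 and 7 prepare sulfone 12 in a side branch.

**Steps most likely to fail**

1. Step 2 (SNAr etherification). The aldehyde may be consumed by hydride transfer between alkoxide–aldehyde adducts (ester formation of the Tishchenko type), and addition to a ring deactivated by the para acetal oxygen may be slow. The fallback changes the activating group to one that cannot add alkoxide and brings the formyl group in afterwards. It sets out from 3. Purchased 2-fluoro-5-hydroxybenzonitrile F1 would be protected (NaH, MOMCl, THF–DMF, 0 °C) to 2-fluoro-5-(methoxymethoxy)benzonitrile F2. Alkoxide 4, made from 3 as before, would displace fluoride from F2 (THF, 18-crown-6, rt) to give (S)-2-[(3,7-dimethylocta-1,6-dien-3-yl)oxy]-5-(methoxymethoxy)benzonitrile F3. Partial reduction with i-Bu2AlH (toluene, −78 °C) and hydrolysis of the aldimine with aqueous potassium sodium tartrate should give aldehyde 5, where the route is rejoined.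

2. Step 10 (ring-closing metathesis). Ruthenium may load on the hindered vinyl group at C2 and close a five-membered ring onto the trisubstituted chain olefin, which cuts off the side chain; if six-ring closure is slow, the aryl vinyl group may also dimerise. The fallback masks the competing olefin before the ring is closed. It sets out from 6.
   - Epoxidation of the trisubstituted olefin (mCPBA, NaHCO3, CH2Cl2, −20 °C) would give 1-{[(3S)-5-(3,3-dimethyloxiran-2-yl)-3-methylpent-1-en-3-yl]oxy}-2-ethenyl-4-(methoxymethoxy)benzene F4 (both oxirane epimers).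
   - Ring-closing metathesis of F4 with the same catalyst, where only the two terminal olefins remain, should give (2S)-2-[2-(3,3-dimethyloxiran-2-yl)ethyl]-6-(methoxymethoxy)-2-methyl-2H-chromene F5.
   - Base-induced epoxide opening with diethylaluminium 2,2,6,6-tetramethylpiperidide, Et2Al(NC9H18) (toluene, 0 °C), would give 5-[(2S)-6-(methoxymethoxy)-2-methyl-2H-chromen-2-yl]-2-methylpent-1-en-3-ol F6.
   - PBr3 (Et2O, −20 °C) with allylic transposition should give predominantly (2S)-2-[(3E)-5-bromo-4-methylpent-3-en-1-yl]-6-(methoxymethoxy)-2-methyl-2H-chromene F7.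
   - Alkylation of lithiated sulfone 13 with F7 would give (2S)-6-(methoxymethoxy)-2-methyl-2-[(3E)-4-methyl-6-(phenylsulfonyl)-6-(2,6,6-trimethylcyclohex-1-en-1-yl)hex-3-en-1-yl]-2H-chromene F8.
   - Desulfonylation of F8 with Na(Hg)/Na2HPO4 should give 16, where the route is rejoined.

3. Step 9 (desulfonylation). The intermediate allyl anion may be protonated at the ring carbon, which moves the ring double bond to the exocyclic position, and sulfinate may be lost by base-induced elimination to a diene. The fallback removes the sulfone from the plan and joins the two allyl units directly. It sets out from 8 and from 10. Alcohol 10 would be converted (MsCl, LiCl, 2,4,6-collidine, DMF, 0 °C) to β-cyclogeranyl chloride F9. Activated barium (from BaI2 and lithium biphenylide, THF, −78 °C) would turn F9 into β-cyclogeranylbarium chloride F10. Addition of bromide 8 at −78 °C should give, by allyl–allyl coupling at the unsubstituted carbon of both partners with retention of the E olefin, compound 15, where the route is rejoined.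

**Further compounds**

F1 | step 2 | 2-fluoro-5-hydroxybenzonitrile | N#Cc1cc(O)ccc1F
F2 | step 2 | 2-fluoro-5-(methoxymethoxy)benzonitrile | N#Cc1cc(OCOC)ccc1F
F3 | step 2 | (S)-2-[(3,7-dimethylocta-1,6-dien-3-yl)oxy]-5-(methoxymethoxy)benzonitrile | C=C[C@@](C)(Oc1ccc(OCOC)cc1C#N)CCC=C(C)C
F4 | step 10 | 1-{[(3S)-5-(3,3-dimethyloxiran-2-yl)-3-methylpent-1-en-3-yl]oxy}-2-ethenyl-4-(methoxymethoxy)benzene, both oxirane epimers | C=C[C@@](C)(Oc1ccc(OCOC)cc1C=C)CCC1OC1(C)C
F5 | step 10 | (2S)-2-[2-(3,3-dimethyloxiran-2-yl)ethyl]-6-(methoxymethoxy)-2-methyl-2H-chromene | CC1(C)OC1CC[C@@]2(C)C=Cc3cc(OCOC)ccc3O2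
F6 | step 10 | 5-[(2S)-6-(methoxymethoxy)-2-methyl-2H-chromen-2-yl]-2-methylpent-1-en-3-ol, both carbinol epimers | C=C(C)C(O)CC[C@@]1(C)C=Cc2cc(OCOC)ccc2O1
F7 | step 10 | (2S)-2-[(3E)-5-bromo-4-methylpent-3-en-1-yl]-6-(methoxymethoxy)-2-methyl-2H-chromene | BrC/C(C)=C/CC[C@@]1(C)C=Cc2cc(OCOC)ccc2O1
F8 | step 10 | (2S)-6-(methoxymethoxy)-2-methyl-2-[(3E)-4-methyl-6-(phenylsulfonyl)-6-(2,6,6-trimethylcyclohex-1-en-1-yl)hex-3-en-1-yl]-2H-chromene | CC1=C(C(C/C(C)=C/CC[C@@]2(C)C=Cc3cc(OCOC)ccc3O2)S(=O)(=O)c2ccccc2)C(C)(C)CCC1
F9 | step 9 | β-cyclogeranyl chloride, 2-(chloromethyl)-1,3,3-trimethylcyclohexene | ClCC1=C(C)CCCC1(C)C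
F10 | step 9 | β-cyclogeranylbarium chloride | Cl[Ba]CC1=C(C)CCCC1(C)C
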